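## Retrosynthetic overview

1. The target is (2S,3R,2''S,3''R), with both heterocycles 2,3-trans. The last disconnection is the 7''-O–CH3 bond, which leads back to a C2-symmetric 7,7''-diol whose two 7-OH groups are homotopic.
2. Both O1–C2 bonds are cut at once. This gives an achiral, open Cα–Cα'-linked bichalcone, the aromatic counterpart of the bis(quinone methide) that chalcone coupling is thought to give in the plant.
3. In the forward direction one chiral base/hydrogen-bond catalyst closes ring C of the first half and then ring C of the second half in one flask. All four stereocentres arise here.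
4. The bichalcone is cut at its two aroyl–Cα bonds into 1,4-bis(4-methoxyphenyl)butadiyne and two phloroglucinaldehyde units (twofold hydroacylation). The future C3–C3'' bond is the central σ-bond of the diyne, made by Glaser coupling.
5. Rings A and B are bought. Only the two rings C are made.

The pseudo-enantiomer of the thiourea in step 4, quinidine- or quinine-derived, is chosen to give the 2S sense of ring closure.

## Route

Step 1
Reactants: 1 4-ethynylanisole (2 equiv)
Product: 2 1,4-bis(4-methoxyphenyl)buta-1,3-diyne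
Conditions: CuCl (5 mol %), TMEDA (10 mol %), O2 (1 atm), acetone, rt
Reagents that add atoms: none
Why: Glaser–Hay oxidative homocoupling of a terminal arylacetylene through copper acetylides is high-yielding for electron-rich arylalkynes and creates no stereocentre.

Step 2
Reactants: 3 2,4,6-trihydroxybenzaldehyde
Product: 4 2-hydroxy-4,6-bis(tert-butyldimethylsilyloxy)benzaldehyde
Conditions: TBSCl (2.05 equiv), imidazole (2.5 equiv), DMF, 0 °C to rt
Reagents that add atoms: tert-butyldimethylsilyl chloride, CC(C)(C)[Si](C)(C)Cl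
Why: In this regioselective phenol silylation the acidic 4-OH and one ortho-OH react while the last ortho-OH stays locked in a hydrogen bond to the formyl group (the usual 4,6-bis-protection pattern of acylphloroglucinols), which leaves the chelating OH needed in step 3 and masks the phenols that would otherwise close the rings racemically there.

Step 3
Reactants: 2 1,4-bis(4-methoxyphenyl)buta-1,3-diyne (1 equiv); 4 2-hydroxy-4,6-bis(tert-butyldimethylsilyloxy)benzaldehyde (2.2 equiv)
Product: 7 (2E,3E)-2,3-bis(4-methoxybenzylidene)-1,4-bis(2,4,6-trihydroxyphenyl)butane-1,4-dione, via enynone mono-adduct 5 (not isolated), via tetrasilyl bichalcone 6 (not isolated)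
Conditions: [RhCl(cod)]2 (2.5 mol %), 1,1'-bis(diphenylphosphino)ferrocene (5 mol %), Na2CO3 (10 mol %), toluene, 80 °C, dark; then THF, pyridine, HF·pyridine, 0 °C
Reagents that add atoms: none
Why: Proposed new method: in this twofold chelation-assisted alkyne hydroacylation the phenoxide of monovalent rhodium formed from 4 inserts into the formyl C–H bond, the acyl hydride of trivalent rhodium adds syn across one triple bond with H on the aryl-bearing carbon and rhodium on the inner carbon next to the remaining π-system (the regiochemistry seen in hydroboration of conjugated diynes and in hydroacylation of 1-aryl-1-alkynes), reductive elimination gives (E)-5 and a second cycle gives (E,E)-6, whose single hydrogen-bonded 2'-OH does not cyclise under these weakly basic conditions, and buffered HF then cleaves the four aryl silyl ethers without releasing a free phenoxide, the closest known reaction type being rhodium/diphosphine-catalysed hydroacylation of internal alkynes with salicylaldehydes to 2'-hydroxy-α-substituted enones.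

Step 4
Reactants: 7 (2E,3E)-2,3-bis(4-methoxybenzylidene)-1,4-bis(2,4,6-trihydroxyphenyl)butane-1,4-dione
Product: 9 (2S,3R,2''S,3''R)-5,5'',7,7''-tetrahydroxy-4',4'''-dimethoxy-3,3''-biflavanone, via monocyclised flavanone-chalcone 8 (not isolated)
Conditions: 9-epi-quinidine- or 9-epi-quinine-derived N-[3,5-bis(trifluoromethyl)phenyl]-N'-(6'-methoxycinchonan-9-yl)thiourea (20 mol %, the pseudo-enantiomer that gives 9), toluene–THF 5:1, −20 °C, argon, dark; meso isomer removed on silica, then one recrystallisation
Reagents that add atoms: none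
Why: Proposed new method: in this catalytic enantioselective twofold intramolecular oxa-Michael addition (chalcone-to-flavanone closure) the quinuclidine nitrogen takes the proton of one ortho-phenol while the thiourea and the second, hydrogen-bonded ortho-OH activate the carbonyl group, the ion-paired phenoxide attacks one face of the 4-methoxybenzylidene carbon (an O-methylated quinone-methide-like acceptor) to set C-2 as S, amine-mediated keto–enol equilibration puts the bulky C-3 substituent trans-diequatorial (3R), the same events in 8 set 2''S and 3''R, and since two catalyst-controlled closures are needed the wrong-sense events end up mainly in the separable meso isomer (Horeau-type amplification), the closest known reaction type being cinchona-thiourea-catalysed enantioselective cyclisation of 2'-hydroxychalcone-type enones to flavanones.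

Step 5
Reactants: 9 (2S,3R,2''S,3''R)-5,5'',7,7''-tetrahydroxy-4',4'''-dimethoxy-3,3''-biflavanone
Product: 10 ruixianglangdusu B, (2S,3R,2''S,3''R)-5,5'',7-trihydroxy-4',4''',7''-trimethoxy-3,3''-biflavanone
Conditions: TMSCHN2 (1.0 equiv, slow addition), toluene–MeOH 4:1, 0 °C
Reagents that add atoms: (trimethylsilyl)diazomethane, C[Si](C)(C)C=[N+]=[N-]
Why: In this phenol O-methylation by a diazoalkane the two 7-OH groups are the only non-chelated phenols and are homotopic in C2-symmetric 9, so one equivalent gives a single mono-ether (statistical, about half, with unreacted 9 recovered and recycled and the dimethyl ether separable), while the 5-OH groups stay hydrogen-bonded and the neutral cold medium allows neither enolisation nor ring opening, so no stereocentre is touched.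

## Compound list

1 | 4-ethynylanisole | C#Cc1ccc(OC)cc1 | starting material
2 | 1,4-bis(4-methoxyphenyl)buta-1,3-diyne | COc1ccc(C#CC#Cc2ccc(OC)cc2)cc1 | intermediate
3 | 2,4,6-trihydroxybenzaldehyde | O=Cc1c(O)cc(O)cc1O | starting material
4 | 2-hydroxy-4,6-bis(tert-butyldimethylsilyloxy)benzaldehyde | O=Cc1c(O)cc(O[Si](C)(C)C(C)(C)C)cc1O[Si](C)(C)C(C)(C)C | intermediate
5 | (E)-1-[2-hydroxy-4,6-bis(tert-butyldimethylsilyloxy)phenyl]-3-(4-methoxyphenyl)-2-[(4-methoxyphenyl)ethynyl]prop-2-en-1-one | COc1ccc(/C=C(/C(=O)c2c(O)cc(O[Si](C)(C)C(C)(C)C)cc2O[Si](C)(C)C(C)(C)C)C#Cc2ccc(OC)cc2)cc1 | intermediate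
6 | (2E,3E)-1,4-bis[2-hydroxy-4,6-bis(tert-butyldimethylsilyloxy)phenyl]-2,3-bis(4-methoxybenzylidene)butane-1,4-dione | COc1ccc(/C=C(/C(=O)c2c(O)cc(O[Si](C)(C)C(C)(C)C)cc2O[Si](C)(C)C(C)(C)C)C(=C/c2ccc(OC)cc2)\C(=O)c2c(O)cc(O[Si](C)(C)C(C)(C)C)cc2O[Si](C)(C)C(C)(C)C)cc1 | intermediate
7 | (2E,3E)-2,3-bis(4-methoxybenzylidene)-1,4-bis(2,4,6-trihydroxyphenyl)butane-1,4-dione (hexahydroxy bichalcone) | COc1ccc(/C=C(/C(=O)c2c(O)cc(O)cc2O)C(=C/c2ccc(OC)cc2)\C(=O)c2c(O)cc(O)cc2O)cc1 | intermediate
8 | (2S,3R)-5,7-dihydroxy-2-(4-methoxyphenyl)-3-[(E)-1-(4-methoxyphenyl)-3-oxo-3-(2,4,6-trihydroxyphenyl)prop-1-en-2-yl]chroman-4-one | COc1ccc([C@H]2Oc3cc(O)cc(O)c3C(=O)[C@@H]2C(=C/c2ccc(OC)cc2)\C(=O)c2c(O)cc(O)cc2O)cc1 | intermediate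
9 | (2S,3R,2''S,3''R)-5,5'',7,7''-tetrahydroxy-4',4'''-dimethoxy-3,3''-biflavanone | COc1ccc([C@H]2Oc3cc(O)cc(O)c3C(=O)[C@@H]2[C@H]2C(=O)c3c(O)cc(O)cc3O[C@@H]2c2ccc(OC)cc2)cc1 | intermediate
10 | ruixianglangdusu B, (2S,3R,2''S,3''R)-5,5'',7-trihydroxy-4',4''',7''-trimethoxy-3,3''-biflavanone | COc1ccc([C@H]2Oc3cc(O)cc(O)c3C(=O)[C@@H]2[C@H]2C(=O)c3c(O)cc(OC)cc3O[C@@H]2c2ccc(OC)cc2)cc1 | target

## Step count and risks

Total step count: 5. Longest linear sequence: 4 (3 → 4 → 7 → 9 → 10, or equally 1 → 2 → 7 → 9 → 10).

**Step 3.** The risks are the regiochemistry at the diyne and a slow second addition next to the hindered aroyl group.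

The fallback drops C–H activation and makes the two aroyl–Cα bonds by carbonyl addition. It sets out from 2, with 4 as partner, and comes back to the route at 6.

Twofold syn-hydroboration of 2 with dicyclohexylborane puts boron on the two inner carbons of a conjugated diyne. It gives (1Z,3Z)-2,3-bis(dicyclohexylboryl)-1,4-bis(4-methoxyphenyl)buta-1,3-diene F1. Boron–zinc exchange with Et2Zn gives (1E,3E)-2,3-bis(ethylzincio)-1,4-bis(4-methoxyphenyl)buta-1,3-diene F2. F2 adds with retention of alkene geometry to the zinc phenoxide of 4. The product is (2E,3E)-1,4-bis[2-hydroxy-4,6-bis(tert-butyldimethylsilyloxy)phenyl]-2,3-bis(4-methoxybenzylidene)butane-1,4-diol F3, a set of carbinol epimers whose configuration does not matter. MnO2 in CH2Cl2 oxidises F3 to 6, which is desilylated as in step 3.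

**Step 4.** The risks are the level of induction with a hexaphenolic substrate, uncatalysed closure, and drift of 8 to a conjugated enedione. A per-ring selectivity of 9:1 would already give about 81:18:1 of 9, meso isomer and enantiomer.

The fallback gives up catalyst control and separates the stereoisomers. It sets out from 7 and comes back at 9.

Et3N in MeOH at rt closes 7 under thermodynamic control to the trans,trans products. These are 9, its enantiomer (2R,3S,2''R,3''S)-5,5'',7,7''-tetrahydroxy-4',4'''-dimethoxy-3,3''-biflavanone F4, and the meso isomer (2S,3R,2''R,3''S)-5,5'',7,7''-tetrahydroxy-4',4'''-dimethoxy-3,3''-biflavanone F5. F5 is removed on silica. 9 is separated from F4 by preparative chiral SFC on amylose tris(3,5-dimethylphenylcarbamate). F4 and F5 are returned to Et3N/MeOH at 50 °C, where ring opening and reclosure re-equilibrate them for another pass.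

**Step 5.** The risk is the statistical ceiling of about one half and the three-component separation.

The fallback builds the difference between the halves before the rings close. It sets out from 2 and 4 at the stage of 5 and comes back at 10.

With 2 in threefold excess the hydroacylation is stopped at 5, which is isolated. Commercial 2,6-dihydroxy-4-methoxybenzaldehyde is monosilylated to 2-hydroxy-4-methoxy-6-(tert-butyldimethylsilyloxy)benzaldehyde F6. A second hydroacylation of 5 with F6 gives the unsymmetrical trisilyl bichalcone (2E,3E)-1-[2-hydroxy-4,6-bis(tert-butyldimethylsilyloxy)phenyl]-4-[2-hydroxy-4-methoxy-6-(tert-butyldimethylsilyloxy)phenyl]-2,3-bis(4-methoxybenzylidene)butane-1,4-dione F7. Buffered HF·pyridine gives the pentahydroxy bichalcone (2E,3E)-1-(2,6-dihydroxy-4-methoxyphenyl)-2,3-bis(4-methoxybenzylidene)-4-(2,4,6-trihydroxyphenyl)butane-1,4-dione F8. The catalyst of step 4 closes both rings of F8 to give 10 directly, without any late methylation.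

## Further compounds

F1 | step 3 | (1Z,3Z)-2,3-bis(dicyclohexylboryl)-1,4-bis(4-methoxyphenyl)buta-1,3-diene | COc1ccc(/C=C(/B(C2CCCCC2)C2CCCCC2)C(=C/c2ccc(OC)cc2)\B(C2CCCCC2)C2CCCCC2)cc1
F2 | step 3 | (1E,3E)-2,3-bis(ethylzincio)-1,4-bis(4-methoxyphenyl)buta-1,3-diene | COc1ccc(/C=C(/[Zn]CC)C(=C/c2ccc(OC)cc2)\[Zn]CC)cc1
F3 | step 3 | (2E,3E)-1,4-bis[2-hydroxy-4,6-bis(tert-butyldimethylsilyloxy)phenyl]-2,3-bis(4-methoxybenzylidene)butane-1,4-diol (carbinol epimers) | COc1ccc(/C=C(/C(O)c2c(O)cc(O[Si](C)(C)C(C)(C)C)cc2O[Si](C)(C)C(C)(C)C)C(=C/c2ccc(OC)cc2)\C(O)c2c(O)cc(O[Si](C)(C)C(C)(C)C)cc2O[Si](C)(C)C(C)(C)C)cc1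
F4 | step 4 | (2R,3S,2''R,3''S)-5,5'',7,7''-tetrahydroxy-4',4'''-dimethoxy-3,3''-biflavanone | COc1ccc([C@@H]2Oc3cc(O)cc(O)c3C(=O)[C@H]2[C@@H]2C(=O)c3c(O)cc(O)cc3O[C@H]2c2ccc(OC)cc2)cc1
F5 | step 4 | (2S,3R,2''R,3''S)-5,5'',7,7''-tetrahydroxy-4',4'''-dimethoxy-3,3''-biflavanone (meso) | COc1ccc([C@H]2Oc3cc(O)cc(O)c3C(=O)[C@@H]2[C@@H]2C(=O)c3c(O)cc(O)cc3O[C@H]2c2ccc(OC)cc2)cc1
F6 | step 5 | 2-hydroxy-4-methoxy-6-(tert-butyldimethylsilyloxy)benzaldehyde | O=Cc1c(O)cc(OC)cc1O[Si](C)(C)C(C)(C)C
F7 | step 5 | (2E,3E)-1-[2-hydroxy-4,6-bis(tert-butyldimethylsilyloxy)phenyl]-4-[2-hydroxy-4-methoxy-6-(tert-butyldimethylsilyloxy)phenyl]-2,3-bis(4-methoxybenzylidene)butane-1,4-dione | COc1ccc(/C=C(/C(=O)c2c(O)cc(O[Si](C)(C)C(C)(C)C)cc2O[Si](C)(C)C(C)(C)C)C(=C/c2ccc(OC)cc2)\C(=O)c2c(O)cc(OC)cc2O[Si](C)(C)C(C)(C)C)cc1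
F8 | step 5 | (2E,3E)-1-(2,6-dihydroxy-4-methoxyphenyl)-2,3-bis(4-methoxybenzylidene)-4-(2,4,6-trihydroxyphenyl)butane-1,4-dione | COc1ccc(/C=C(/C(=O)c2c(O)cc(O)cc2O)C(=C/c2ccc(OC)cc2)\C(=O)c2c(O)cc(OC)cc2O)cc1
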